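## The problem

CNP0265879.1 (27) is a C2-symmetric dimer. Each half is a lindenane unit: a cyclopentane fused to a cyclopropane and carrying an exocyclic methylene (C4=C15), a trans-fused cyclohexane, and a spiro-fused α-methylbutenolide. The halves are joined head to head by a cyclobutane made of C8, C9, C9′ and C8′.

Each half has six stereocentres (C1, C3, C5, C8, C9, C10). C10 is an all-carbon quaternary centre bonded directly to the cyclobutane carbon C9, and C8 is a fully substituted, oxygen-bearing spiro carbon, so the two C9–C10 bonds sit in the most crowded part of the molecule and are the hardest to make. The six-membered rings are cis-fused to the cyclobutane and lie on opposite faces of it (C10/C10′ trans, O8/O8′ trans). Within each half, H5 is anti to the C14 methyl and the cyclopropane methylene is syn to it.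

Control can flow from one centre per half. A resolved carbinol at C3 can set C10 by a suprafacial shift. C10 then biases C9 (through the transition state of that shift) and C1/C3 (its large C9 branch shields one face of the five-membered ring). The tether from C10 fixes C8 when the six-membered ring closes.

Three groups are fragile. The methylene next to the cyclopropane is sensitive to acid and electrophiles. The butenolides are sensitive to base (γ-deprotonation at C6). A cyclobutane with oxygen on C8/C8′ next to a ketone can open by retro-aldol or ketol shift. These groups should therefore appear late or be handled mildly.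

The enabling feature is that the chain C8–C9–C9′–C8′ is a succinic acid whose α-carbons each carry the quaternary C10 of a five-membered ring that can still hold a C1=C3 alkene. Each half is thus a γ,δ-unsaturated acid C8(=O)–C9–C10–C1=C3, the retron of an ester enolate Claisen rearrangement, present twice.

## Retrosynthesis

**Butenolides.** In 27 the bonds C7=C11 and O8–C12 of both lactones are cut. This leads to bis(phosphonopropanoate) 26, and from there to bis(α-ketol) 24 and phosphono acid 25. Carrying the lactones through earlier steps is ruled out by their base sensitivity. The cut removes two rings and three carbons per half. The forward steps must acylate hindered tertiary hydroxyls without forming an alkoxide and then condense the phosphonate carbanion with the C7 ketone (intramolecular Horner–Wadsworth–Emmons reaction).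

**Six-membered rings.** In 24 the C7–C8 bonds are cut. C7 arrives as an aldehyde and C8 as a ketone of cyclobutane-1,2-dione 23, and the bond is formed with umpolung at C7 (crossed benzoin reaction). Cutting C6–C7 or C5–C6 instead would leave the oxygenated quaternary C8 to be built on a preformed chain. With the C7–C8 cut, the tether from C10 can deliver C7 only to the face of C8 cis to C10, so C8 and C8′ need no separate control. 23 has two rings and two stereocentres fewer.

**Cyclobutane.** In 23 the C8–C8′ bond is cut, through ketol 22 and ene-diol bis(silyl ether) 21, back to succinate diester 20 (acyloin condensation). The other ring bonds (C8–C9, C9–C9′) are poorer cuts because they would break the succinic acid chain on which the key step depends. The precursor is an open-chain diester. The forward step must leave C9 and C9′ untouched (they become trans on the ring), and the silyl ethers and alkenes must tolerate sodium.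

**Five-membered rings.** In 20 the carbons C15 and C2 and the oxygen at C4 are removed in turn. 20 comes from bis(cyclopropyl ketone) 18 and phosphonium salt 19, 18 from bis(enone) 16 and sulfoxonium salt 17, and 16 from diester 15 by allylic oxidation. These operations are placed before the cyclobutane is closed. At this stage C5 is not yet a ring-fusion carbon, and its stable configuration (side chain anti to the large C9 branch) is the wanted one. Later, a C4 ketone would sit next to a trans ring fusion that can epimerise, and basic reagents would meet the butenolides. 15 contains only the C1=C3 alkenes, exactly what the key step delivers.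

**Key disconnection.** 15 is the dimethyl ester (with iodomethane 14) of succinic acid 13. In 13 both C9–C10 bonds are cut, which leads through bis(silyl ester) 12 and bis(silyl ketene acetal) 11 to bis(cyclopentenyl) succinate 10. Alkylation or conjugate addition at a neopentyl position would be the neighbouring options. The sigmatropic route is preferred because it forms the bond intramolecularly, creates the quaternary carbon and its tertiary neighbour together, and transfers the carbinol configuration to C10. Two skeletal bonds and four stereocentres disappear. The forward step must give one C9/C9′ diastereomer, the C2-symmetric one, which requires uniform ketene acetal geometry and one transition-state shape at both ends.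

**Diester.** 10 is cut at both acyl–oxygen bonds to succinyl chloride 9 and two molecules of alcohol 8. The alcohol must be a single enantiomer (otherwise meso and racemic diesters form), and its hydroxyl must be trans to the side chain so that the new bond forms anti to it.

**Cyclopentenol.** 8 comes from racemic enone 7 by carbonyl reduction. Hydride reagents attack a 4-substituted cyclopentenone anti to the substituent and so favour the cis alcohol. The reduction is therefore placed under catalyst control, which fixes the carbinol configuration in both enantiomers of 7. Only the (S)-enone can then give trans alcohol 8, and material from the (R)-enone is removed as a diastereomer. Resolution and the trans relationship are obtained in one step. 7 is the product of a vinylogous ester alkylation–transposition: the methyl comes from methyllithium 5 (through adduct 6), and the side chain from iodide 2 and dienolate 3 of 3-ethoxycyclopent-2-en-1-one 1 (through 4). The iodide is chosen over the bromide because 2-silyloxyethyl halides are sluggish electrophiles.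

## Roads not taken

Alternative 1: Crossed partition of the cyclobutane by an intramolecular ketene–alkene cycloaddition.
- **Cut and key step:** The ring is cut at C8–C9 and C8′–C9′. Ketene A1, generated by dehydrohalogenation with Et3N, would add across a trans C9=C9′ alkene to give cyclobutanone A2, closing the cyclobutane and one six-membered ring together.
- **Merits:** C8 is formed directly as an oxygenated spiro carbon in a C–C bond-forming step, and the product is a stable cyclobutanone. No cyclobutane-1,2-dione and no tertiary ketol are needed.
- **Weak points:** C2 symmetry is lost, so the halves must be made differently (one carries the butenolide, the other a 2-butynyl chain), and the second butenolide needs a later carbonylative closure on a strained ketone. The C9=C9′ alkene joins two quaternary carbons, so the hard C9–C10 bonds are moved elsewhere, not solved. The ketene must add to a very hindered, unactivated alkene with the right face and orientation.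
- **Comparison:** For building the four-membered ring this road is better than the chosen plan, whose steps 10–13 pass through fragile intermediates. Against that, the chosen plan treats both halves at once in every step and makes C9–C10 and the C10 stereocentre in the same operation from a simple symmetric ester.

Alternative 2: Tartrate-like cyclobutane core and double Dieckmann annulation.
- **Cut and key step:** The cut is C6–C7 on both sides. KN(SiMe3)2 would deprotonate tetraester A3 at C6 and C6′, and attack on the C7 esters would give bis(β-keto ester) A4.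
- **Merits:** Both oxygenated quaternary carbons are present from the start as silyl ethers, and a two-directional six-ring Dieckmann closure is reliable. This is safer than the dione and benzoin steps of the chosen plan.
- **Weak points:** A3 is itself the problem: a cyclobutane with four contiguous stereocentres whose C9 and C9′ carry the quaternary C10 units, so the C9–C10 bonds would have to be made on or before a crowded ring without a clear method. The β-silyloxy ester array can open the cyclobutane by retro-aldol under strong base. The ester carbon on C6 must be removed afterwards and the butenolide carbons added, which lengthens the end game.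
- **Comparison:** The chosen plan accepts a riskier ring closure in exchange for a precursor (10) that is made in four steps and a key step that solves the C9–C10 problem.

Alternative 3: Late hydroxyl-directed double cyclopropanation.
- **Cut and key step:** The cut is C1–C2 and C2–C3 on both sides. Et2Zn and CH2I2 would transfer a methylene to each C1=C3 alkene of bis(cyclopentenol) A5 from the face of the C4 hydroxyl, giving bis(cyclopropyl carbinol) A6.
- **Merits:** Facial control by a hydroxyl is more certain than the steric control used in step 8 of the chosen plan. The butenolide alkenes are inert to the zinc carbenoid, and the acid-sensitive vinylcyclopropane appears only at the end.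
- **Weak points:** This step does not address the core, so C9–C10 and the cyclobutane still need a solution such as the chosen key step. The C4 hydroxyl must be set syn to C14 on a late intermediate. The C4 carbinols must then be oxidised and methylenated next to a trans ring fusion whose C5 hydrogen can epimerise, in the presence of base-sensitive butenolides.
- **Comparison:** The chosen plan finishes the five-membered rings early, when C5 is not at a ring fusion, and keeps the directed cyclopropanation as the fallback for step 8.

Key step: step 5

Remark: atoms are numbered as in the lindenane skeleton throughout, and the cis alcohol formed beside 8 in step 3 is assumed to be separable from 8 by chromatography.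

## Route

Step 1
Reactants: 1 3-ethoxycyclopent-2-en-1-one; 2 tert-butyl(2-iodoethoxy)dimethylsilane
Product: 4 rac-5-[2-(tert-butyldimethylsilyloxy)ethyl]-3-ethoxycyclopent-2-en-1-one, via lithium dienolate 3 (not isolated)
Conditions: LiN(iPr)2, THF, −78 °C; then 2, DMPU, −78 → −20 °C
Reagents that add atoms: tert-butyl(2-iodoethoxy)dimethylsilane, ICCO[Si](C)(C)C(C)(C)C
Why: Stork–Danheiser kinetic α′-alkylation of a vinylogous ester: LiN(iPr)2 removes a C5 proton and the dienolate displaces the primary iodide with DMPU as cosolvent; the new stereocentre forms as a racemate and is sorted out in step 3.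

Step 2
Reactants: 4 rac-5-[2-(tert-butyldimethylsilyloxy)ethyl]-3-ethoxycyclopent-2-en-1-one; 5 methyllithium
Product: 7 rac-4-[2-(tert-butyldimethylsilyloxy)ethyl]-3-methylcyclopent-2-en-1-one, via lithium alkoxide 6 (not isolated)
Conditions: MeLi, THF, −78 → 0 °C; then 1 M aqueous HCl, 0 °C, short contact
Reagents that add atoms: methyllithium, [Li]C; water, O
Why: 1,2-addition of MeLi to the vinylogous ester carbonyl, then acid-induced hydrolysis and dehydration (Stork–Danheiser transposition), should move the carbonyl to the former enol ether carbon and leave the methyl on the alkene carbon next to the side-chain carbon; brief cold acid should spare the primary silyl ether.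

Step 3
Reactants: 7 rac-4-[2-(tert-butyldimethylsilyloxy)ethyl]-3-methylcyclopent-2-en-1-one
Product: 8 (1S,4S)-4-[2-(tert-butyldimethylsilyloxy)ethyl]-3-methylcyclopent-2-en-1-ol (hydroxyl trans to the side chain)
Conditions: (R)-2-methyl-CBS-oxazaborolidine (20 mol %), catecholborane, toluene, −78 °C; chromatographic removal of the cis diastereomer
Reagents that add atoms: none
Why: Corey–Bakshi–Shibata reduction run as a divergent reaction on a racemate: the catalyst, which treats the alkenyl arm as the large group, should fix the carbinol as S in both enantiomers, so the (S)-enone gives trans alcohol 8 and the (R)-enone the cis diastereomer; the enantiomer of 8 could form only against both catalyst and substrate preference, so the trans fraction should be of high enantiomeric purity.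

Step 4
Reactants: 8 (1S,4S)-4-[2-(tert-butyldimethylsilyloxy)ethyl]-3-methylcyclopent-2-en-1-ol (2 equiv); 9 succinyl chloride
Product: 10 bis{(1S,4S)-4-[2-(tert-butyldimethylsilyloxy)ethyl]-3-methylcyclopent-2-en-1-yl} butanedioate
Conditions: pyridine, DMAP (cat.), CH2Cl2, −20 → 0 °C
Reagents that add atoms: succinyl chloride, ClC(=O)CCC(=O)Cl
Why: Acylation of a secondary allylic alcohol by a diacid chloride; no bond at the carbinol carbon is broken, so the configuration is retained, and buffering by pyridine guards the ionisable allylic ester against HCl.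

Step 5
Reactants: 10 bis{(1S,4S)-4-[2-(tert-butyldimethylsilyloxy)ethyl]-3-methylcyclopent-2-en-1-yl} butanedioate
Product: 13 (2S,3S)-2,3-bis{(1R,5R)-5-[2-(tert-butyldimethylsilyloxy)ethyl]-1-methylcyclopent-2-en-1-yl}butanedioic acid, via bis(silyl ketene acetal) 11 (not isolated), via bis(trimethylsilyl) ester 12 (not isolated)
Conditions: LiN(iPr)2 (2.5 equiv), Me3SiCl, THF–DMPU, −78 °C; then 23 → 60 °C; aqueous citric acid work-up
Reagents that add atoms: none
Why: Double Ireland–Claisen rearrangement: LiN(iPr)2 in THF–DMPU deprotonates both α-carbons of the succinate and Me3SiCl traps the enolates as the (Z,Z)-bis(silyl ketene acetal) 11, in which each ketene acetal carbon (C9, C9′) has the other cis to its OSiMe3 group. On warming, each allyl ketene acetal unit undergoes a suprafacial [3,3]-sigmatropic shift in which C9 bonds to the methyl-bearing alkene carbon C10 while the C3–O bond breaks and the alkene moves to C1=C3; aqueous acid then cleaves the silyl esters of 12. The closest known reactions are the Ireland–Claisen rearrangement of diallyl succinates through their bis(silyl ketene acetals) and of cyclopent-2-enyl esters to quaternary carbons; no ring is closed, and two C–C bonds and four stereocentres are formed. C10 and C10′ are controlled by the carbinol carbon C3: the new bond appears on the face that the oxygen leaves, which is anti to the C5 side chain. C9 and C9′ are controlled by ketene acetal geometry and transition-state shape: a Z ketene acetal of a cycloalkenyl ester should react through the boat-like arrangement, which keeps the OSiMe3-bearing carbon off the ring, puts the succinate chain at the periphery next to the C10 methyl and the hydrogen over the ring, and leads to the 2S,3S configuration of 13. Because both cyclopentenyl groups have the same absolute configuration, equal selection at the two ends gives the C2-symmetric diacid; the step therefore needs uniform Z geometry (secured by DMPU) and boat over chair (secured by the ring and by the bulk of the chain, which is larger still in the second shift). An end with E geometry, if it reacted through the chair-like arrangement that also keeps the chain at the periphery, would give the same configuration, so incomplete geometric control should cost less than in an open-chain case. Silylation at −78 °C keeps the monoenolate from condensation or ketene loss before both ends are trapped.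

Step 6
Reactants: 13 (2S,3S)-2,3-bis{(1R,5R)-5-[2-(tert-butyldimethylsilyloxy)ethyl]-1-methylcyclopent-2-en-1-yl}butanedioic acid; 14 iodomethane
Product: 15 dimethyl (2S,3S)-2,3-bis{(1R,5R)-5-[2-(tert-butyldimethylsilyloxy)ethyl]-1-methylcyclopent-2-en-1-yl}butanedioate
Conditions: MeI, K2CO3, DMF, 23 °C
Reagents that add atoms: iodomethane, CI
Why: O-alkylation of the carboxylates (SN2 at methyl), which is insensitive to the neopentyl-like crowding of the carboxyl groups; no stereocentre is touched.

Step 7
Reactants: 15 dimethyl (2S,3S)-2,3-bis{(1R,5R)-5-[2-(tert-butyldimethylsilyloxy)ethyl]-1-methylcyclopent-2-en-1-yl}butanedioate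
Product: 16 bis(enone): diester 15 with ketones at C4 and C4′ (two 4-oxocyclopent-2-en-1-yl units; stereocentres as in 15)
Conditions: CrO3, 3,5-dimethylpyrazole, CH2Cl2, −20 °C
Reagents that add atoms: chromium trioxide, O=[Cr](=O)=O
Why: Allylic oxidation by the CrO3–3,5-dimethylpyrazole complex: C4 is the only allylic carbon of each cyclopentene that bears hydrogen (C10 is quaternary), and oxidation with transposition to C1 is disfavoured next to the quaternary carbon, so the enone should form as C4=O conjugated with C1=C3; silyl ethers and esters are inert.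

Step 8
Reactants: 16 bis(enone); 17 trimethylsulfoxonium iodide
Product: 18 bis(cyclopropyl ketone): dimethyl 2,3-bis{3-[2-(tert-butyldimethylsilyloxy)ethyl]-2-methyl-4-oxobicyclo[3.1.0]hexan-2-yl}butanedioate (cyclopropane methylene syn to the ring methyl)
Conditions: Me3S(O)I, NaH, DMSO, 23 °C
Reagents that add atoms: trimethylsulfoxonium iodide, C[S+](C)(C)=O.[I-]
Why: Corey–Chaykovsky cyclopropanation: dimethylsulfoxonium methylide adds to C1 in conjugate fashion and the enolate closes the three-membered ring at C3; the ylide should approach C1 anti to the large C9 branch on the adjacent quaternary C10, on the face of the C14 methyl, which sets C1 and C3 with the methylene syn to C14 as in 27.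

Step 9
Reactants: 18 bis(cyclopropyl ketone); 19 methyltriphenylphosphonium bromide
Product: 20 bis(methylene) diester: dimethyl 2,3-bis{3-[2-(tert-butyldimethylsilyloxy)ethyl]-2-methyl-4-methylidenebicyclo[3.1.0]hexan-2-yl}butanedioate
Conditions: Ph3PCH3Br, KOtBu, THF, 0 → 50 °C
Reagents that add atoms: methyltriphenylphosphonium bromide, C[P+](c1ccccc1)(c1ccccc1)c1ccccc1.[Br-]
Why: Wittig methylenation of a bicyclo[3.1.0]hexan-2-one, a ketone class that is methylenated routinely; the hindered methyl esters should not react with the ylide, and C5 (α to the ketone) already has its more stable configuration with the side chain anti to the C9 branch.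

Step 10
Reactants: 20 bis(methylene) diester
Product: 21 1,2-bis(trimethylsilyloxy)cyclobut-1-ene with the two bicyclohexyl groups trans at C3 and C4 (lindenane C9 and C9′)
Conditions: Na (dispersion), Me3SiCl, THF, ultrasound, 0 → 23 °C; filtration under argon
Reagents that add atoms: chlorotrimethylsilane, C[Si](C)(C)Cl
Why: Acyloin condensation with in situ silylation: electron transfer from sodium to both esters, C8–C8′ coupling to the four-membered ring (the standard succinate-to-cyclobutene closure) and trapping of the ene-diolate as its bis(silyl ether), which suppresses base-induced side reactions; C9 and C9′ are not touched and end up trans, and the low temperature avoids conrotatory opening of the trans-3,4-disubstituted cyclobutene.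

Step 11
Reactants: 21 bis(silyloxy)cyclobutene
Product: 22 2-hydroxycyclobutan-1-one with the two 3-(2-hydroxyethyl)bicyclohexyl groups trans at C3 and C4 (mixture at the carbinol carbon)
Conditions: HF·pyridine, pyridine, THF, 0 → 23 °C
Reagents that add atoms: none
Why: Fluoride-driven cleavage of all four Si–O bonds (two silyl enol ethers, two primary silyl ethers); the ene-diol tautomerises to the α-ketol, and the pyridine buffer protects the methylene–cyclopropane units from acid.

Step 12
Reactants: 22 ketol diol
Product: 23 cyclobutane-1,2-dione with the two 3-(2-oxoethyl)bicyclohexyl groups trans at C3 and C4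
Conditions: Dess–Martin periodinane, pyridine, CH2Cl2, 0 → 23 °C; filtration through Celite, no aqueous work-up, used at once
Reagents that add atoms: none
Why: Dess–Martin oxidation of the two primary alcohols to aldehydes and of the α-ketol to the 1,2-dione in one operation; the carbinol epimers of 22 converge, and water is excluded because cyclobutane-1,2-diones hydrate and contract.

Step 13
Reactants: 23 dione dialdehyde
Product: 24 bis(α-ketol): heptacyclic 8,8′-dihydroxy-7,7′-diketone in which each new cyclohexanone is cis-fused to the cyclobutane (hydroxyls trans to each other)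
Conditions: 2-(pentafluorophenyl)-6,7-dihydro-5H-pyrrolo[2,1-c][1,2,4]triazol-2-ium tetrafluoroborate (20 mol %), iPr2NEt (20 mol %), CH2Cl2, 23 °C
Reagents that add atoms: none
Why: Two intramolecular crossed aldehyde–ketone benzoin reactions under carbene catalysis: the carbene adds to each aldehyde, the resulting hydroxy-enamine (acyl anion equivalent at C7) attacks the strained, highly electrophilic ketone C8 in a 6-exo closure, and proton transfer with loss of the carbene gives the C7 ketone and the C8 tertiary alcohol; the tether from C10 can reach C8 only on the face of C10, so C8 and C8′ should form with the configuration of 27, and the weak base keeps the new alkoxides short-lived.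

Step 14
Reactants: 24 bis(α-ketol); 25 2-(diethoxyphosphoryl)propanoic acid
Product: 26 bis[2-(diethoxyphosphoryl)propanoate] of 24 (mixture at the phosphorus-bearing carbons)
Conditions: DCC, DMAP, CH2Cl2, 0 → 23 °C
Reagents that add atoms: 2-(diethoxyphosphoryl)propanoic acid, CCOP(=O)(OCC)C(C)C(=O)O
Why: Carbodiimide (Steglich-type) esterification; acids with an acidic α-hydrogen are known to acylate tertiary alcohols under these conditions, and the near-neutral medium avoids the alkoxides that could open the cyclobutane by retro-aldol; the new stereocentres are destroyed in step 15.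

Step 15
Reactants: 26 bis(phosphonopropanoate)
Product: 27 CNP0265879.1
Conditions: NaH, THF, 0 → 23 °C
Reagents that add atoms: none
Why: Intramolecular Horner–Wadsworth–Emmons reaction on both sides: each phosphonate carbanion adds to its C7 ketone in a five-membered closure and loss of diethyl phosphate gives the C7=C11 butenolide; no stereocentre is formed and the oxygen on C8 is already acylated, so the strained core is no longer at risk.

## Compound list

1 | 3-ethoxycyclopent-2-en-1-one | CCOC1=CC(=O)CC1 | starting material
2 | tert-butyl(2-iodoethoxy)dimethylsilane | ICCO[Si](C)(C)C(C)(C)C | starting material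
3 | lithium 3-ethoxycyclopenta-1,3-dien-1-olate (α′-dienolate of 1) | [Li+].CCOC1=CC([O-])=CC1 | intermediate (not isolated)
4 | rac-5-[2-(tert-butyldimethylsilyloxy)ethyl]-3-ethoxycyclopent-2-en-1-one | CCOC1=CC(=O)C(CCO[Si](C)(C)C(C)(C)C)C1 | intermediate
5 | methyllithium | [Li]C | starting material
6 | lithium 3-ethoxy-1-methyl-5-[2-(tert-butyldimethylsilyloxy)ethyl]cyclopent-2-en-1-olate (diastereomer mixture, racemic) | [Li+].CCOC1=CC(C)([O-])C(CCO[Si](C)(C)C(C)(C)C)C1 | intermediate (not isolated)
7 | rac-4-[2-(tert-butyldimethylsilyloxy)ethyl]-3-methylcyclopent-2-en-1-one | CC1=CC(=O)CC1CCO[Si](C)(C)C(C)(C)C | intermediate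
8 | (1S,4S)-4-[2-(tert-butyldimethylsilyloxy)ethyl]-3-methylcyclopent-2-en-1-ol | O[C@@H]1C=C(C)[C@@H](CCO[Si](C)(C)C(C)(C)C)C1 | intermediate
9 | succinyl chloride (butanedioyl dichloride) | ClC(=O)CCC(=O)Cl | starting material
10 | bis{(1S,4S)-4-[2-(tert-butyldimethylsilyloxy)ethyl]-3-methylcyclopent-2-en-1-yl} butanedioate | O=C(CCC(=O)O[C@@H]1C=C(C)[C@@H](CCO[Si](C)(C)C(C)(C)C)C1)O[C@@H]1C=C(C)[C@@H](CCO[Si](C)(C)C(C)(C)C)C1 | intermediate
11 | (1Z,3Z)-1,4-bis{[(1S,4S)-4-[2-(tert-butyldimethylsilyloxy)ethyl]-3-methylcyclopent-2-en-1-yl]oxy}-1,4-bis(trimethylsilyloxy)buta-1,3-diene | C[Si](C)(C)O/C(O[C@@H]1C=C(C)[C@@H](CCO[Si](C)(C)C(C)(C)C)C1)=C\C=C(/O[Si](C)(C)C)O[C@@H]1C=C(C)[C@@H](CCO[Si](C)(C)C(C)(C)C)C1 | intermediate (not isolated)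
12 | bis(trimethylsilyl) ester of 13 | C1C=C[C@@]([C@@H](C(=O)O[Si](C)(C)C)[C@H](C(=O)O[Si](C)(C)C)[C@@]2(C)C=CC[C@@H]2CCO[Si](C)(C)C(C)(C)C)(C)[C@H]1CCO[Si](C)(C)C(C)(C)C | intermediate (not isolated)
13 | (2S,3S)-2,3-bis{(1R,5R)-5-[2-(tert-butyldimethylsilyloxy)ethyl]-1-methylcyclopent-2-en-1-yl}butanedioic acid | C1C=C[C@@]([C@@H](C(=O)O)[C@H](C(=O)O)[C@@]2(C)C=CC[C@@H]2CCO[Si](C)(C)C(C)(C)C)(C)[C@H]1CCO[Si](C)(C)C(C)(C)C | intermediate
14 | iodomethane | CI | starting material
15 | dimethyl (2S,3S)-2,3-bis{(1R,5R)-5-[2-(tert-butyldimethylsilyloxy)ethyl]-1-methylcyclopent-2-en-1-yl}butanedioate | C1C=C[C@@]([C@@H](C(=O)OC)[C@H](C(=O)OC)[C@@]2(C)C=CC[C@@H]2CCO[Si](C)(C)C(C)(C)C)(C)[C@H]1CCO[Si](C)(C)C(C)(C)C | intermediate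
16 | bis(enone): dimethyl 2,3-bis{5-[2-(tert-butyldimethylsilyloxy)ethyl]-1-methyl-4-oxocyclopent-2-en-1-yl}butanedioate, stereocentres as in 15 | O=C1C=C[C@@]([C@@H](C(=O)OC)[C@H](C(=O)OC)[C@@]2(C)C=CC(=O)[C@@H]2CCO[Si](C)(C)C(C)(C)C)(C)[C@H]1CCO[Si](C)(C)C(C)(C)C | intermediate
17 | trimethylsulfoxonium iodide | C[S+](C)(C)=O.[I-] | starting material
18 | bis(cyclopropyl ketone): dimethyl 2,3-bis{3-[2-(tert-butyldimethylsilyloxy)ethyl]-2-methyl-4-oxobicyclo[3.1.0]hexan-2-yl}butanedioate, cyclopropane methylene syn to the ring methyl | O=C1[C@H]2C[C@H]2[C@@]([C@@H](C(=O)OC)[C@H](C(=O)OC)[C@@]2(C)[C@@H]4C[C@@H]4C(=O)[C@@H]2CCO[Si](C)(C)C(C)(C)C)(C)[C@H]1CCO[Si](C)(C)C(C)(C)C | intermediate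
19 | methyltriphenylphosphonium bromide | C[P+](c1ccccc1)(c1ccccc1)c1ccccc1.[Br-] | starting material
20 | bis(methylene) diester: dimethyl 2,3-bis{3-[2-(tert-butyldimethylsilyloxy)ethyl]-2-methyl-4-methylidenebicyclo[3.1.0]hexan-2-yl}butanedioate | C=C1[C@H]2C[C@H]2[C@@]([C@@H](C(=O)OC)[C@H](C(=O)OC)[C@@]2(C)[C@@H]4C[C@@H]4C(=C)[C@@H]2CCO[Si](C)(C)C(C)(C)C)(C)[C@H]1CCO[Si](C)(C)C(C)(C)C | intermediate
21 | 1,2-bis(trimethylsilyloxy)cyclobut-1-ene with the two silyloxyethyl-substituted bicyclohexyl groups trans at C3 and C4 | C=C1[C@H]2C[C@H]2[C@@]([C@@H]3[C@H](C(O[Si](C)(C)C)=C3O[Si](C)(C)C)[C@@]2(C)[C@@H]4C[C@@H]4C(=C)[C@@H]2CCO[Si](C)(C)C(C)(C)C)(C)[C@H]1CCO[Si](C)(C)C(C)(C)C | intermediate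
22 | 2-hydroxycyclobutan-1-one with the two 3-(2-hydroxyethyl)bicyclohexyl groups trans at C3 and C4 (mixture at the carbinol carbon) | C=C1[C@H]2C[C@H]2[C@@]([C@@H]3[C@H](C(O)C3=O)[C@@]2(C)[C@@H]4C[C@@H]4C(=C)[C@@H]2CCO)(C)[C@H]1CCO | intermediate
23 | cyclobutane-1,2-dione with the two 3-(2-oxoethyl)bicyclohexyl groups trans at C3 and C4 | C=C1[C@H]2C[C@H]2[C@@]([C@@H]3[C@H](C(=O)C3=O)[C@@]2(C)[C@@H]4C[C@@H]4C(=C)[C@@H]2CC=O)(C)[C@H]1CC=O | intermediate
24 | bis(α-ketol): heptacyclic 8,8′-dihydroxy-7,7′-diketone (lindenane numbering) | C=C1[C@H]2C[C@H]2[C@@]2(C)[C@H]1CC(=O)[C@]3(O)[C@H]2[C@H]1[C@@]2(C)[C@@H]4C[C@@H]4C(=C)[C@@H]2CC(=O)[C@]13O | intermediate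
25 | 2-(diethoxyphosphoryl)propanoic acid | CCOP(=O)(OCC)C(C)C(=O)O | starting material
26 | bis[2-(diethoxyphosphoryl)propanoate] of 24 | C=C1[C@H]2C[C@H]2[C@@]2(C)[C@H]1CC(=O)[C@]3(OC(=O)C(C)P(=O)(OCC)OCC)[C@H]2[C@H]1[C@@]2(C)[C@@H]4C[C@@H]4C(=C)[C@@H]2CC(=O)[C@]13OC(=O)C(C)P(=O)(OCC)OCC | intermediate
27 | CNP0265879.1 | C=C1[C@H]2C[C@H]2[C@@]2(C)[C@H]1CC1=C(C)C(=O)O[C@]13[C@H]2[C@H]1[C@@]2(C)[C@@H]4C[C@@H]4C(=C)[C@@H]2CC2=C(C)C(=O)O[C@@]213 | target

## Step count and least certain steps

Total: 15 steps. Longest linear sequence: 15 steps (1 → 27); every step after step 4 acts on both halves at once.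

**Step 5 (key step).**
- Risk: erosion of simple diastereoselection at C9/C9′ if chair and boat paths compete or the ketene acetal geometry is mixed; breakdown of the monoenolate (condensation, ketene loss) before both ends are silylated; a slow second shift at the crowded quaternary terminus.
- Fallback (8 → 13): the two bonds are made one at a time so that each rearrangement can be controlled and purified separately. Alcohol 8 is acylated with succinic anhydride to the hydrogen succinate F1. Its dianion (carboxylate and ester enolate; LiN(iPr)2, Me3SiCl) rearranges once to the monosubstituted succinic acid F2. The unhindered carboxyl of F2 is esterified with a second equivalent of 8 (DCC, DMAP; the other carboxyl is neopentyl-like) to the acid ester F3. A second Ireland–Claisen rearrangement of F3 returns to 13.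

**Step 13.**
- Risk: cleavage of the C8–C8′ bond, either by attack of the carbene on the dione or by retro-aldol opening of the cyclobutane from the C8′ alkoxide once C7 is a ketone; ketol ring expansion of the 1-acylcyclobutanol units.
- Fallback (22 → 27): a route in which no alkoxide ever stands next to a ketone. Only the primary alcohols of 22 are oxidised (TEMPO, PhI(OAc)2) to the ketol dialdehyde F4. F4 is olefinated with 2-(triphenylphosphoranylidene)propanal to the ketol bis(enal) F5, and the ketol is then oxidised (Dess–Martin periodinane) to the dione bis(enal) F6. The carbene from 1,3-bis(2,4,6-trimethylphenyl)imidazolium chloride and DBU generates a homoenolate at C7, which adds to C8 while the acyl azolium is captured by the new alkoxide, giving the bis(α-methyl-γ-lactone) F7. Dehydrogenation (LiN(iPr)2, then N-tert-butylbenzenesulfinimidoyl chloride) leads to 27.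

**Step 10.**
- Risk: failure of the hindered esters to couple, over-reduction, or electrocyclic opening of the trans-3,4-disubstituted bis(silyloxy)cyclobutene on warming.
- Fallback (20 → 23): the ring is closed by pinacol coupling instead. Diester 20 is reduced (iBu2AlH, −78 °C) to the dialdehyde F8. F8 is cyclised with SmI2 to the cyclobutane-1,2-diol F9. HF·pyridine gives the tetraol F10, and Swern oxidation of all four hydroxyls returns to 23.

**Step 3.**
- Risk: incomplete catalyst control on the (S)-enone, for which catalyst and substrate preferences oppose each other, giving little trans alcohol or lower enantiomeric purity; difficult separation of the diastereomers.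
- Fallback (7 → 8): Luche reduction of 7 (NaBH4, CeCl3·7H2O) gives the racemic cis alcohol F11 by hydride attack anti to the side chain. Mitsunobu inversion with 4-nitrobenzoic acid gives the racemic trans ester F12, and K2CO3 in methanol gives the racemic trans alcohol F13. Lipase-catalysed acetylation (Burkholderia cepacia lipase, vinyl acetate) then removes the unwanted enantiomer and leaves 8.

**Step 8.**
- Risk: insufficient facial selectivity of ylide attack at C1, or epimerisation at C5 under the basic conditions.
- Fallback (15 → 18): the face is set by a hydroxyl. Diester 15 is oxidised with SeO2 and tBuOOH (ene reaction at C1 anti to the C9 branch, then [2,3]-shift) to the bis(allylic alcohol) F14 with the C4 hydroxyl syn to C14. Simmons–Smith cyclopropanation (Et2Zn, CH2I2) directed by that hydroxyl gives the bis(cyclopropyl carbinol) F15, and Dess–Martin oxidation returns to 18.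

## Further compounds

F1 | step 5 | 4-{[(1S,4S)-4-[2-(tert-butyldimethylsilyloxy)ethyl]-3-methylcyclopent-2-en-1-yl]oxy}-4-oxobutanoic acid | OC(=O)CCC(=O)O[C@@H]1C=C(C)[C@@H](CCO[Si](C)(C)C(C)(C)C)C1
F2 | step 5 | (2S)-2-{(1R,5R)-5-[2-(tert-butyldimethylsilyloxy)ethyl]-1-methylcyclopent-2-en-1-yl}butanedioic acid | C1C=C[C@@]([C@@H](C(=O)O)CC(=O)O)(C)[C@H]1CCO[Si](C)(C)C(C)(C)C
F3 | step 5 | 4-[(1S,4S)-cyclopentenyl] ester of F2 (C1 carboxyl free) | C1C=C[C@@]([C@@H](C(=O)O)CC(=O)O[C@@H]2C=C(C)[C@@H](CCO[Si](C)(C)C(C)(C)C)C2)(C)[C@H]1CCO[Si](C)(C)C(C)(C)C
F4 | step 13 | ketol dialdehyde (22 with both side chains as CH2CHO) | C=C1[C@H]2C[C@H]2[C@@]([C@@H]3[C@H](C(O)C3=O)[C@@]2(C)[C@@H]4C[C@@H]4C(=C)[C@@H]2CC=O)(C)[C@H]1CC=O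
F5 | step 13 | ketol bis(enal) with (E)-3-formylbut-2-enyl side chains | C=C1[C@H]2C[C@H]2[C@@]([C@@H]3[C@H](C(O)C3=O)[C@@]2(C)[C@@H]4C[C@@H]4C(=C)[C@@H]2C/C=C(/C=O)C)(C)[C@H]1C/C=C(/C=O)C
F6 | step 13 | cyclobutane-1,2-dione bis(enal) | C=C1[C@H]2C[C@H]2[C@@]([C@@H]3[C@H](C(=O)C3=O)[C@@]2(C)[C@@H]4C[C@@H]4C(=C)[C@@H]2C/C=C(/C=O)C)(C)[C@H]1C/C=C(/C=O)C
F7 | step 13 | 7,11,7′,11′-tetrahydro derivative of 27 (bis(α-methyl-γ-lactone), mixture at C7 and C11) | C=C1[C@H]2C[C@H]2[C@@]2(C)[C@H]1CC1C(C)C(=O)O[C@]13[C@H]2[C@H]1[C@@]2(C)[C@@H]4C[C@@H]4C(=C)[C@@H]2CC2C(C)C(=O)O[C@@]213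
F8 | step 10 | dialdehyde from 20 (both CO2Me groups as CHO) | C=C1[C@H]2C[C@H]2[C@@]([C@@H](C=O)[C@H](C=O)[C@@]2(C)[C@@H]4C[C@@H]4C(=C)[C@@H]2CCO[Si](C)(C)C(C)(C)C)(C)[C@H]1CCO[Si](C)(C)C(C)(C)C
F9 | step 10 | cyclobutane-1,2-diol with the two silyloxyethyl-substituted bicyclohexyl groups trans at C3 and C4 (mixture at the carbinol carbons) | C=C1[C@H]2C[C@H]2[C@@]([C@@H]3[C@H](C(O)C3O)[C@@]2(C)[C@@H]4C[C@@H]4C(=C)[C@@H]2CCO[Si](C)(C)C(C)(C)C)(C)[C@H]1CCO[Si](C)(C)C(C)(C)C
F10 | step 10 | tetraol (F9 without the silyl groups) | C=C1[C@H]2C[C@H]2[C@@]([C@@H]3[C@H](C(O)C3O)[C@@]2(C)[C@@H]4C[C@@H]4C(=C)[C@@H]2CCO)(C)[C@H]1CCO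
F11 | step 3 | rac-cis-4-[2-(tert-butyldimethylsilyloxy)ethyl]-3-methylcyclopent-2-en-1-ol (racemate, one enantiomer drawn) | O[C@@H]1C=C(C)[C@H](CCO[Si](C)(C)C(C)(C)C)C1
F12 | step 3 | rac-trans-4-[2-(tert-butyldimethylsilyloxy)ethyl]-3-methylcyclopent-2-en-1-yl 4-nitrobenzoate (racemate, one enantiomer drawn) | O=C(O[C@@H]1C=C(C)[C@@H](CCO[Si](C)(C)C(C)(C)C)C1)c1ccc(cc1)[N+]([O-])=O
F13 | step 3 | rac-trans-4-[2-(tert-butyldimethylsilyloxy)ethyl]-3-methylcyclopent-2-en-1-ol (racemate of 8, one enantiomer drawn) | O[C@@H]1C=C(C)[C@@H](CCO[Si](C)(C)C(C)(C)C)C1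
F14 | step 8 | bis(allylic alcohol): 15 with hydroxyl at C4 and C4′ syn to the ring methyl | O[C@H]1C=C[C@@]([C@@H](C(=O)OC)[C@H](C(=O)OC)[C@@]2(C)C=C[C@H](O)[C@@H]2CCO[Si](C)(C)C(C)(C)C)(C)[C@H]1CCO[Si](C)(C)C(C)(C)C
F15 | step 8 | bis(cyclopropyl carbinol): 18 with C4 and C4′ as carbinols syn to the cyclopropane methylene | O[C@H]1[C@H]2C[C@H]2[C@@]([C@@H](C(=O)OC)[C@H](C(=O)OC)[C@@]2(C)[C@@H]4C[C@@H]4[C@H](O)[C@@H]2CCO[Si](C)(C)C(C)(C)C)(C)[C@H]1CCO[Si](C)(C)C(C)(C)C
A1 | alternative 1 | butenolide-derived ketene tethered to the trans C9=C9′ alkene | C=C1[C@H]2C[C@H]2[C@@](/C=C/[C@@]2(C)[C@@H]4C[C@@H]4C(=C)[C@@H]2CC#CC)(C)[C@H]1CC1=C(C)C(=O)OC1=C=O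
A2 | alternative 1 | cyclobutanone with one butenolide and one 2-butynyl side chain | C=C1[C@H]2C[C@H]2[C@@]2(C)[C@H]1CC1=C(C)C(=O)O[C@]13[C@H]2[C@H](C3=O)[C@@]2(C)[C@@H]4C[C@@H]4C(=C)[C@@H]2CC#CC
A3 | alternative 2 | cyclobutane tetraester with triethylsilyloxy groups on C8 and C8′ | C=C1[C@H]2C[C@H]2[C@@]([C@H]3[C@@](O[Si](CC)(CC)CC)(C(=O)OC)[C@](O[Si](CC)(CC)CC)(C(=O)OC)[C@@H]3[C@@]2(C)[C@@H]4C[C@@H]4C(=C)[C@@H]2CC(=O)OC)(C)[C@H]1CC(=O)OC
A4 | alternative 2 | bis(β-keto ester), drawn as its enol | C=C1[C@H]2C[C@H]2[C@@]2(C)[C@H]1C(C(=O)OC)=C(O)[C@]3(O[Si](CC)(CC)CC)[C@H]2[C@H]1[C@@]2(C)[C@@H]4C[C@@H]4C(=C)[C@@H]2C(C(=O)OC)=C(O)[C@]13O[Si](CC)(CC)CC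
A5 | alternative 3 | bis(cyclopentenol) bis(butenolide) | O[C@H]1C=C[C@@]2(C)[C@H]1CC1=C(C)C(=O)O[C@]13[C@H]2[C@H]1[C@@]2(C)C=C[C@H](O)[C@@H]2CC2=C(C)C(=O)O[C@@]213
A6 | alternative 3 | bis(cyclopropyl carbinol) bis(butenolide) | O[C@H]1[C@H]2C[C@H]2[C@@]2(C)[C@H]1CC1=C(C)C(=O)O[C@]13[C@H]2[C@H]1[C@@]2(C)[C@@H]4C[C@@H]4[C@H](O)[C@@H]2CC2=C(C)C(=O)O[C@@]213
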